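I took four neighbouring flasks with one charge, which differed in their vessel and in what was dosed.

    substrate + target → side product (k1 = 0.036 M⁻¹ min⁻¹)
    substrate + free catalyst → catalyst intermediate A (k2 = 9.0 M⁻¹ min⁻¹)
    catalyst intermediate B → free catalyst + target (k3 = 1.7 min⁻¹)
    coupling partner + catalyst intermediate A → catalyst intermediate B (k4 = 2.2 M⁻¹ min⁻¹)

the same everywhere: free catalyst 0.81 mM
- theta: substrate 0.11 M; coupling partner 0.440 M (fed, over 20.0 h); time 25 h; a stirred flask in which coupling partner is dosed at a steady rate over 20.0 h without added volume, worked up at 25 h
- gamma: substrate 0.11 M; coupling partner 0.440 M; a single well-mixed tank run continuously and read at steady state, 25 h in it on average
- eta: substrate 0.11 M; coupling partner 0.440 M; time 25 h; everything together in a closed stirred flask, run for 25 h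
- delta: substrate 0.11 M (fed, over 20.0 h); coupling partner 0.440 M; time 25 h; a stirred flask in which substrate is dosed at a steady rate over 20.0 h without added volume, worked up at 25 h

- in percentages every species weighs as the substrate in it: one side product counts as two
- the stated concentrations are those of everything mixed, before any reaction; amounts are the same in each set-up
- the feed brings no volume worth counting
- run time (theta): 25 h

- the set-up with the highest share of target in all that became target or side product, at the outlet or at the end ("none" if the first two lie within 2 percentage points) (theta / gamma / eta / delta / none)
- share of target in all that became target or side product, at the outlet or at the end, theta
- share of target in all that became target or side product, at the outlet or at the end, gamma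
- share of target in all that became target or side product, at the outlet or at the end, eta
- share of target in all that became target or side product, at the outlet or at the end, delta

I first asked which given numbers had to be known well. In the side step target takes substrate at a rate proportional to [substrate][target], and in the entry step free catalyst takes it at a rate proportional to [substrate][free catalyst], so [substrate] cancels from their ratio. With free catalyst as the resting state, the side constant, the entry constant and the catalyst charge meet in one quantity: the crossover target, the [target] at which the side step takes substrate as fast as the entry step, which is the entry constant times the catalyst charge over the side constant, 0.203 M.

I solved the two ends, with the catalyst held as free catalyst. With a substrate charge far below the crossover, the share of target falls short of whole by about the charge over the crossover. With a charge far above it, [target] stalls at the crossover, so the share is the crossover over the charge. Joining them, the share is the crossover over the crossover plus the charge, 64.8%. Doubling the substrate charge, or halving the catalyst charge, reckons to 47.9%, so these numbers matter.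

The coupling partner and the last two constants act through one correction, which divides the crossover by one plus a term. In delta, I reckoned that during the feed dosing holds [substrate] near the feed rate over the entry constant times the catalyst charge, 0.0126 M, and the term is 0.183. At the start of eta it is 1.61, larger than my figure for delta during its feed, though it falls as the substrate of eta is used. So I put delta ahead of eta and took delta as my candidate for best, with an estimate for delta running from 60.9% to 64.8%.

The forecast, holding that “the catalyst cycle can be treated as quasi-steady”, gave 49% for theta, 53.3% for gamma, 57% for eta and 63.5% for delta, with delta best. The simulation gave 49.1%, 53.3%, 57.6% and 64.0% in that order, so delta came first. Delta's reading lay inside my range, lower than the joined share. Its substrate stood at 0.0124 M after 12.5 h, and its final [target] of 0.0699 M stayed below the crossover. A neighbour of theta charged with 0.028 M of substrate reckons to 87.9%; that flask gave 83.7%, against 64.8% reckoned and 49.1% found for theta itself.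

Its constants come from no measurement; what happens was integrated by code.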